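**Assumption:** (2S)-liquiritigenin (natural, licorice-derived 4′,7-dihydroxyflavanone) is bought as the single enantiomer and its ee is checked on receipt. The target is taken as drawn, i.e. (2S)-7-hydroxy-2-[4-methoxy-3,5-bis(3-methylbut-2-enyl)phenyl]chroman-4-one.

## Retrosynthetic overview

1. Target ⇒ its 7-O-pivalate (final mild deacylation).
2. Both aryl–prenyl C–C bonds ⇒ one visible-light Ni/photoredox reductive double prenylation of the 3′,5′-dibromo-4′-methoxyflavanone with prenyl acetate (key step, proposed new).
3. Dibromoanisole ⇒ O-methylation and ortho,ortho′-dibromination of the B-ring phenol, both made site-selective by a 7-O-pivalate.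
4. No ring is formed in the route: the A/C chromanone, the B ring and the C2 (S) stereocentre are bought intact in (2S)-liquiritigenin, and C2 is never a reacting centre.

## Route

**Step 1**
Reactants: 1, (2S)-liquiritigenin [(2S)-7-hydroxy-2-(4-hydroxyphenyl)chroman-4-one]; 2, pivaloyl chloride
Product: 3, (2S)-2-(4-hydroxyphenyl)-4-oxochroman-7-yl pivalate
Conditions: PivCl (1.05 equiv), i-Pr2NEt (1.1 equiv), CH2Cl2/THF, −20 → 0 °C
Reagents that add atoms: pivaloyl chloride, CC(C)(C)C(=O)Cl
Why: Selective O-acylation of the more acidic phenol: the 7-OH is a vinylogous acid (pKa ≈ 7.5 vs ≈ 10 for 4′-OH), so one equivalent of hindered amine ionises only it and the bulky acyl chloride caps it; C2 is untouched at low temperature.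

**Step 2**
Reactants: 3, (2S)-2-(4-hydroxyphenyl)-4-oxochroman-7-yl pivalate; 4, N-bromosuccinimide
Product: 5, (2S)-2-(3,5-dibromo-4-hydroxyphenyl)-4-oxochroman-7-yl pivalate
Conditions: NBS (2.05 equiv), MeCN, 0 °C → rt, dark
Reagents that add atoms: N-bromosuccinimide, BrN1C(=O)CCC1=O
Why: Electrophilic aromatic bromination goes to both positions ortho to the only free phenol (para is blocked), because the A ring is deactivated by the ketone and the pivalate; neutral, dark conditions leave C2–H and C3–H alone.

**Step 3**
Reactants: 5, (2S)-2-(3,5-dibromo-4-hydroxyphenyl)-4-oxochroman-7-yl pivalate; 6, trimethylsilyldiazomethane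
Product: 7, (2S)-2-(3,5-dibromo-4-methoxyphenyl)-4-oxochroman-7-yl pivalate
Conditions: TMSCHN2 (2 equiv), toluene/MeOH 4:1, 0 °C → rt
Reagents that add atoms: trimethylsilyldiazomethane, C[Si](C)(C)C=[N+]=[N-]
Why: Base-free diazoalkane O-methylation of the acidic 2,6-dibromophenol (pKa ≈ 6.7); it avoids the phenoxide/base conditions that open 4′-hydroxyflavanones and racemise C2, and the pivalate and ketone are inert.

**Step 4 (key step)**
Reactants: 7, (2S)-2-(3,5-dibromo-4-methoxyphenyl)-4-oxochroman-7-yl pivalate; 8, prenyl acetate (3-methylbut-2-enyl acetate, 5 equiv)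
Product: 9, (2S)-2-[4-methoxy-3,5-bis(3-methylbut-2-enyl)phenyl]-4-oxochroman-7-yl pivalate
Conditions: NiBr2·glyme (15 mol %), dtbbpy (18 mol %), 4CzIPN (3 mol %), Hantzsch ester (3 equiv), 2,6-lutidine (3 equiv), DMA, 456 nm LEDs, 25 °C, Ar
Reagents that add atoms: prenyl acetate, CC(=O)OCC=C(C)C
Why: Proposed new method: a one-pot, twofold, linear-selective Ni/photoredox cross-electrophile prenylation of an ortho,ortho′-dibromoanisole carried on an epimerisable flavanone, which has not been shown; excited 4CzIPN is reductively quenched by Hantzsch ester and its radical anion (≈ −1.2 V vs SCE, too weak to reduce the aryl ketone at ≈ −1.9 V) generates Ni(0)(dtbbpy), which inserts into each C–Br bond; after one-electron reduction the aryl–Ni species ionises prenyl acetate to an aryl(η3-1,1-dimethylallyl)nickel intermediate that reductively eliminates at the unsubstituted CH2 terminus (quaternary-carbon formation next to OMe is disfavoured), giving prenyl rather than reverse-prenyl; lutidine buffers the HBr/AcOH formed, and no strong base, no nucleophilic prenyl-metal and no light absorbed by the flavanone (<350 nm) reaches C2, so the (S) centre is retained; closest known reaction types are Zn/Mn-driven Ni-catalysed reductive coupling of aryl halides with allylic acetates and Ni/photoredox cross-electrophile coupling with organic reductants.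

**Step 5**
Reactants: 9, (2S)-2-[4-methoxy-3,5-bis(3-methylbut-2-enyl)phenyl]-4-oxochroman-7-yl pivalate
Product: 10, abyssinone IV 4′-OMe ether [(2S)-7-hydroxy-2-[4-methoxy-3,5-bis(3-methylbut-2-enyl)phenyl]chroman-4-one]
Conditions: K2CO3 (1.1 equiv), MeOH, 0 °C, then AcOH quench (pH ≈ 5); chiral HPLC check
Reagents that add atoms: none
Why: Transesterification (methanolysis) of an activated aryl ester whose leaving group is the p-acyl phenoxide; the 7-phenoxide formed suppresses C3 enolisation and ring-opening, so C2 (S) is not scrambled, and the prenyl groups and methyl ether are inert.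

## Compound list

1 | (2S)-liquiritigenin | Oc1ccc([C@@H]2CC(=O)c3ccc(O)cc3O2)cc1 | starting material (chiral pool)
2 | pivaloyl chloride | CC(C)(C)C(=O)Cl | starting material (reagent)
3 | (2S)-2-(4-hydroxyphenyl)-4-oxochroman-7-yl pivalate | Oc1ccc([C@@H]2CC(=O)c3ccc(OC(=O)C(C)(C)C)cc3O2)cc1 | intermediate
4 | N-bromosuccinimide | BrN1C(=O)CCC1=O | starting material (reagent)
5 | (2S)-2-(3,5-dibromo-4-hydroxyphenyl)-4-oxochroman-7-yl pivalate | Oc1c(Br)cc([C@@H]2CC(=O)c3ccc(OC(=O)C(C)(C)C)cc3O2)cc1Br | intermediate
6 | trimethylsilyldiazomethane | C[Si](C)(C)C=[N+]=[N-] | starting material (reagent)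
7 | (2S)-2-(3,5-dibromo-4-methoxyphenyl)-4-oxochroman-7-yl pivalate | COc1c(Br)cc([C@@H]2CC(=O)c3ccc(OC(=O)C(C)(C)C)cc3O2)cc1Br | intermediate
8 | prenyl acetate | CC(=O)OCC=C(C)C | starting material (reagent)
9 | (2S)-2-[4-methoxy-3,5-bis(3-methylbut-2-enyl)phenyl]-4-oxochroman-7-yl pivalate | COc1c(CC=C(C)C)cc([C@@H]2CC(=O)c3ccc(OC(=O)C(C)(C)C)cc3O2)cc1CC=C(C)C | intermediate
10 | abyssinone IV 4′-OMe ether | COc1c(CC=C(C)C)cc([C@@H]2CC(=O)c3ccc(O)cc3O2)cc1CC=C(C)C | target

## Summary

Total steps: 5. Longest linear sequence: 5.

Steps most likely to fail, each with a fallback: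

1. **Step 4 (proposed new double photochemical prenylation).** Risks are mono-coupling, hydrodebromination, prenyl dimerisation and ketyl chemistry. Fallback (known chemistry): twofold Pd-catalysed Stille coupling of 7 with tributyl(3-methylbut-2-enyl)stannane, Pd(PPh3)4, DMF, 90 °C, which is neutral and so safe for C2.
2. **Step 1 (7-O vs 4′-O selectivity, trace epimerisation with amine).** Fallback: start from liquiritin, the (2S)-4′-O-β-D-glucoside, where the 4′-OH is already blocked. Pivaloylate its only phenol (PivCl, aq. NaHCO3/acetone), then remove the sugar with β-glucosidase (pH 5, 37 °C) to reach 3. This costs one extra step and uses no base on a free 4′-phenol.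
3. **Step 5 (ee erosion by base-induced chalcone ring-opening during deacylation).** Fallback: carry the 7-OH through the sequence as the 2-(trimethylsilyl)ethyl carbonate (Teoc, installed as in step 1 with Teoc-Cl) and unmask it by fluoride-triggered fragmentation with TBAF/AcOH, which needs no basic solvolysis.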